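**Retrosynthetic overview**

1. Schizotenuin A 19 comes from the fully protected compound 18 by one acidolysis; 18 is cut at the C5–vinyl bond (Heck) into 5-bromobenzofuran 16 and acrylate 17 of protected (R)-danshensu.
2. The route rests on one feature: C3 of the furan ring carries both ring A (bond C3–C3a) and the ester carbonyl, the pattern left when C4a of a chroman-4-one migrates from the carbonyl carbon C4 to C3.
3. Benzofuran 16 therefore comes from dihydrobenzofuran ester 15 by dehydrogenation, and 15 from 3-diazoflavanone 9 by photochemical Wolff ring contraction, the ketene being taken up by protected danshensu alcohol 13.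
4. Diazo ketone 9 comes from flavanone 7 (detrifluoroacetylative diazo transfer), 7 from chalcone 6, and 6 from acetophenone 3 and aldehyde 5; 13 and 17 come from sodium danshensu 10.
5. Ring order: ring A and the three catechol rings are bought; the pyranone ring is closed in step 5, contracted to the dihydrofuran ring in step 11 and aromatised to the furan ring in step 12.

Key step: step 11

Assumption: commercial sodium danshensu is the (R) enantiomer drawn in the target; the flavanone series is carried racemic at C2 because that centre becomes sp2 in step 12.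

**Route**

Step 1
Reactants: 1 2',3'-dihydroxyacetophenone
Product: 2 1-[2-hydroxy-3-(methoxymethoxy)phenyl]ethanone
Conditions: MOMCl (1.05 equiv), i-Pr2NEt, CH2Cl2, 0 °C
Reagents that add atoms: chloromethyl methyl ether, COCCl
Why: The 2'-OH is tied up in a hydrogen bond to the acetyl carbonyl and is the poorer nucleophile, so this Williamson-type O-alkylation with one equivalent of MOMCl should take place at the free 3'-OH.

Step 2
Reactants: 2 1-[2-hydroxy-3-(methoxymethoxy)phenyl]ethanone
Product: 3 1-[5-bromo-2-hydroxy-3-(methoxymethoxy)phenyl]ethanone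
Conditions: NBS (1.0 equiv), MeCN, 0 → 20 °C
Reagents that add atoms: N-bromosuccinimide, O=C1CCC(=O)N1Br
Why: Electrophilic aromatic bromination should go para to the free phenol (both ortho positions are substituted) and meta to the acetyl group, that is to C5', and NBS releases no HBr that could cleave the MOM acetal.

Step 3
Reactants: 4 protocatechualdehyde
Product: 5 2,2-dimethyl-1,3-benzodioxole-5-carbaldehyde
Conditions: 2,2-dimethoxypropane, TsOH·H2O (cat.), PhMe, reflux, MeOH removed over 4 Å molecular sieves
Reagents that add atoms: 2,2-dimethoxypropane, COC(C)(C)OC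
Why: Acid-catalysed transketalisation to the catechol acetonide is driven by removal of methanol, and any aldehyde dimethyl acetal reverts on aqueous work-up.

Step 4
Reactants: 3 1-[5-bromo-2-hydroxy-3-(methoxymethoxy)phenyl]ethanone; 5 2,2-dimethyl-1,3-benzodioxole-5-carbaldehyde
Product: 6 (E)-1-[5-bromo-2-hydroxy-3-(methoxymethoxy)phenyl]-3-(2,2-dimethyl-1,3-benzodioxol-5-yl)prop-2-en-1-one
Conditions: KOH (aq.), EtOH, 20 °C; AcOH to pH 6 at 0 °C
Reagents that add atoms: none
Why: Claisen–Schmidt aldol condensation with a non-enolisable aldehyde should give the conjugated (E)-enone by dehydration, and the MOM ether, acetonide and aryl bromide are stable to base.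

Step 5
Reactants: 6 (E)-1-[5-bromo-2-hydroxy-3-(methoxymethoxy)phenyl]-3-(2,2-dimethyl-1,3-benzodioxol-5-yl)prop-2-en-1-one
Product: 7 racemic 6-bromo-2-(2,2-dimethyl-1,3-benzodioxol-5-yl)-8-(methoxymethoxy)chroman-4-one
Conditions: NaOAc, EtOH, reflux
Reagents that add atoms: none
Why: The classical chalcone–flavanone isomerisation (intramolecular 6-endo oxa-Michael addition of the phenol) closes the pyranone ring under buffered base; C2 forms racemic, which does not matter because it is aromatised in step 12, and unreacted chalcone can be recycled.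

Step 6
Reactants: 7 racemic 6-bromo-2-(2,2-dimethyl-1,3-benzodioxol-5-yl)-8-(methoxymethoxy)chroman-4-one
Product: 8 6-bromo-2-(2,2-dimethyl-1,3-benzodioxol-5-yl)-8-(methoxymethoxy)-3-(trifluoroacetyl)chroman-4-one (racemic, keto/enol mixture, used crude)
Conditions: LiN(SiMe3)2, THF, −78 °C; CF3CO2CH2CF3, −78 °C; aq. NH4Cl
Reagents that add atoms: 2,2,2-trifluoroethyl trifluoroacetate, O=C(OCC(F)(F)F)C(F)(F)F
Why: Kinetic lithium enolate formation and Claisen-type C-trifluoroacetylation at −78 °C activate C3 for diazo transfer, the low temperature keeping the enolate from opening to the chalcone phenoxide by retro-oxa-Michael reaction before it is acylated.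

Step 7
Reactants: 8 6-bromo-2-(2,2-dimethyl-1,3-benzodioxol-5-yl)-8-(methoxymethoxy)-3-(trifluoroacetyl)chroman-4-one
Product: 9 racemic 6-bromo-3-diazo-2-(2,2-dimethyl-1,3-benzodioxol-5-yl)-8-(methoxymethoxy)chroman-4-one
Conditions: 4-acetamidobenzenesulfonyl azide, Et3N, H2O (1 equiv), MeCN, 20 °C, dark
Reagents that add atoms: 4-acetamidobenzenesulfonyl azide, CC(=O)Nc1ccc(cc1)S(=O)(=O)N=[N+]=[N-]
Why: Regitz diazo transfer with loss of the activating group (detrifluoroacetylative diazo transfer) should deliver the α-diazo ketone, the far more electrophilic trifluoroacetyl group leaving as the N-sulfonyl trifluoroacetamide under an amine base too mild to open the pyranone ring.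

Step 8
Reactants: 10 sodium (R)-3-(3,4-dihydroxyphenyl)lactate (danshensu sodium salt)
Product: 11 (R)-5-[(2,2-dimethyl-1,3-benzodioxol-5-yl)methyl]-2,2-dimethyl-1,3-dioxolan-4-one
Conditions: 2,2-dimethoxypropane, TsOH·H2O (1.1 equiv), acetone/PhMe, reflux
Reagents that add atoms: 2,2-dimethoxypropane, COC(C)(C)OC
Why: Acid-catalysed ketalisation should tie up the catechol as the acetonide and the α-hydroxy acid as the dioxolanone without breaking any bond to the stereocentre, so (R) is kept; any methyl ester formed on the side converges to the same acid in step 9.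

Step 9
Reactants: 11 (R)-5-[(2,2-dimethyl-1,3-benzodioxol-5-yl)methyl]-2,2-dimethyl-1,3-dioxolan-4-one
Product: 12 (R)-3-(2,2-dimethyl-1,3-benzodioxol-5-yl)-2-hydroxypropanoic acid
Conditions: LiOH, THF/H2O, 0 °C; dilute HCl to pH 4 at 0 °C
Reagents that add atoms: lithium hydroxide, [Li+].[OH-]
Why: Saponification of the activated dioxolanone (acyl–oxygen cleavage with loss of acetone) is fast at 0 °C, the catechol ketal is inert to base, and the α-oxido carboxylate formed should not racemise.

Step 10
Reactants: 12 (R)-3-(2,2-dimethyl-1,3-benzodioxol-5-yl)-2-hydroxypropanoic acid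
Product: 13 tert-butyl (R)-3-(2,2-dimethyl-1,3-benzodioxol-5-yl)-2-hydroxypropanoate
Conditions: O-tert-butyl-N,N'-diisopropylisourea, CH2Cl2, 20 °C
Reagents that add atoms: O-tert-butyl-N,N'-diisopropylisourea, CC(C)N=C(OC(C)(C)C)NC(C)C
Why: In this O-alkylisourea esterification only the carboxylic acid is acidic enough to protonate the isourea and take up the tert-butyl group, so the neutral secondary alcohol and the stereocentre are left untouched.

Step 11
Reactants: 9 racemic 6-bromo-3-diazo-2-(2,2-dimethyl-1,3-benzodioxol-5-yl)-8-(methoxymethoxy)chroman-4-one; 13 tert-butyl (R)-3-(2,2-dimethyl-1,3-benzodioxol-5-yl)-2-hydroxypropanoate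
Product: 15 (R)-1-tert-butoxy-3-(2,2-dimethyl-1,3-benzodioxol-5-yl)-1-oxopropan-2-yl 5-bromo-2-(2,2-dimethyl-1,3-benzodioxol-5-yl)-7-(methoxymethoxy)-2,3-dihydro-1-benzofuran-3-carboxylate (C2/C3 diastereomer mixture), via ketene 14 (not isolated)
Conditions: 13 (1.5 equiv), hν (440 nm LED), degassed CH2Cl2, 15 °C; then DMAP (10 mol %), 20 °C
Reagents that add atoms: none
Why: Direct excitation of the s-cis-locked α-diazo ketone expels N2 while the ring A carbon C4a shifts from the carbonyl carbon C4 to the diazo carbon C3 (concerted photo-Wolff rearrangement), giving ketene 14 whose C=C=O carbon is the former C4, and DMAP-assisted addition of the hydroxyl of 13 then forms the C3 ester without a coupling reagent. The closest known reaction type is the photochemical Wolff ring contraction of 2-diazo-1-tetralone and of 3-diazochroman-4-one in alcohols to indane- and 2,3-dihydrobenzofuran-carboxylates. The five-membered O1–C2–C3–C3a–C7a ring is closed by this 1,2-shift, a contraction of the six-membered pyranone ring through the new C3–C3a bond, not by a cyclisation. The new C3 stereocentre is set by protonation of the ester enol, expected mainly anti to the C2 aryl group, and is of no consequence because C2 and C3 both become sp2 in step 12, while the (R) centre of 13 is only O-acylated and cannot change. The step needs migration of ring A and not of the catechol ring, which is certain because only a substituent on the carbonyl carbon can migrate, and it needs the rearrangement to outrun the 1,2-hydride shift from C2 (flavone) and carbene O–H insertion, which the locked s-cis geometry and metal-free irradiation should secure. Light of 440 nm is absorbed only by the diazo ketone, so the C–Br bond and the acetonides are spared.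

Step 12
Reactants: 15 the 2,3-dihydro-1-benzofuran-3-carboxylate ester of step 11 (diastereomer mixture)
Product: 16 (R)-1-tert-butoxy-3-(2,2-dimethyl-1,3-benzodioxol-5-yl)-1-oxopropan-2-yl 5-bromo-2-(2,2-dimethyl-1,3-benzodioxol-5-yl)-7-(methoxymethoxy)-1-benzofuran-3-carboxylate
Conditions: DDQ (1.5 equiv), PhMe, 80 °C
Reagents that add atoms: none
Why: DDQ dehydrogenation by hydride abstraction from C2 (benzylic, α to O1 and para to an acetal oxygen of the aryl group) and loss of the C3 proton should aromatise the furan ring, all C2/C3 diastereomers converging on one compound while the danshensu stereocentre is not involved.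

Step 13
Reactants: 13 tert-butyl (R)-3-(2,2-dimethyl-1,3-benzodioxol-5-yl)-2-hydroxypropanoate
Product: 17 tert-butyl (R)-2-(acryloyloxy)-3-(2,2-dimethyl-1,3-benzodioxol-5-yl)propanoate
Conditions: acryloyl chloride, Et3N, CH2Cl2, 0 °C
Reagents that add atoms: acryloyl chloride, C=CC(=O)Cl
Why: O-acylation of the secondary alcohol by the acid chloride at 0 °C is fast and does not touch the C–H bond of the stereocentre.

Step 14
Reactants: 16 the 5-bromo-1-benzofuran-3-carboxylate ester of step 12; 17 tert-butyl (R)-2-(acryloyloxy)-3-(2,2-dimethyl-1,3-benzodioxol-5-yl)propanoate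
Product: 18 fully protected schizotenuin A: the (E)-acrylate of 17 joined through its β-carbon to C5 of the benzofuran of 16 (three catechol acetonides, two tert-butyl esters, 7-O-MOM)
Conditions: 17 (1.3 equiv), Pd2(dba)3 (2.5 mol %), [HP(t-Bu)3]BF4 (6 mol %), Cy2NMe, 1,4-dioxane, 60 °C
Reagents that add atoms: none
Why: Mizoroki–Heck reaction, in which oxidative addition of zerovalent palladium into the C5–Br bond, syn-insertion of the acrylate and syn-β-hydride elimination should give the (E)-cinnamate, the hindered amine base and moderate temperature being chosen so that neither α-acyloxy ester stereocentre epimerises.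

Step 15
Reactants: 18 fully protected schizotenuin A
Product: 19 schizotenuin A
Conditions: TFA/H2O (9:1), 0 → 20 °C
Reagents that add atoms: none
Why: Global acidolysis should hydrolyse the three catechol acetonides and the MOM acetal and cleave both tert-butyl esters by loss of isobutene, whereas the two ester links to danshensu, the (E)-alkene and both (R) centres are stable to acid.

**Compound list**

1 | 2',3'-dihydroxyacetophenone | CC(=O)c1cccc(O)c1O | starting material
2 | 1-[2-hydroxy-3-(methoxymethoxy)phenyl]ethanone | CC(=O)c1cccc(OCOC)c1O | intermediate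
3 | 1-[5-bromo-2-hydroxy-3-(methoxymethoxy)phenyl]ethanone | CC(=O)c1cc(Br)cc(OCOC)c1O | intermediate
4 | protocatechualdehyde (3,4-dihydroxybenzaldehyde) | O=Cc1ccc(O)c(O)c1 | starting material
5 | 2,2-dimethyl-1,3-benzodioxole-5-carbaldehyde | O=Cc1ccc2OC(C)(C)Oc2c1 | intermediate
6 | (E)-1-[5-bromo-2-hydroxy-3-(methoxymethoxy)phenyl]-3-(2,2-dimethyl-1,3-benzodioxol-5-yl)prop-2-en-1-one | O=C(/C=C/c1ccc2OC(C)(C)Oc2c1)c1cc(Br)cc(OCOC)c1O | intermediate
7 | racemic 6-bromo-2-(2,2-dimethyl-1,3-benzodioxol-5-yl)-8-(methoxymethoxy)chroman-4-one | O=C1CC(c2ccc3OC(C)(C)Oc3c2)Oc2c(OCOC)cc(Br)cc12 | intermediate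
8 | 6-bromo-2-(2,2-dimethyl-1,3-benzodioxol-5-yl)-8-(methoxymethoxy)-3-(trifluoroacetyl)chroman-4-one (racemic, C2/C3 and keto/enol mixture) | O=C1C(C(=O)C(F)(F)F)C(c2ccc3OC(C)(C)Oc3c2)Oc2c(OCOC)cc(Br)cc12 | intermediate
9 | racemic 6-bromo-3-diazo-2-(2,2-dimethyl-1,3-benzodioxol-5-yl)-8-(methoxymethoxy)chroman-4-one | [N-]=[N+]=C1C(c2ccc3OC(C)(C)Oc3c2)Oc2c(OCOC)cc(Br)cc2C1=O | intermediate
10 | sodium (R)-3-(3,4-dihydroxyphenyl)lactate (danshensu sodium salt) | O[C@H](Cc1ccc(O)c(O)c1)C(=O)[O-].[Na+] | starting material
11 | (R)-5-[(2,2-dimethyl-1,3-benzodioxol-5-yl)methyl]-2,2-dimethyl-1,3-dioxolan-4-one | CC1(C)O[C@H](Cc2ccc3OC(C)(C)Oc3c2)C(=O)O1 | intermediate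
12 | (R)-3-(2,2-dimethyl-1,3-benzodioxol-5-yl)-2-hydroxypropanoic acid | O[C@H](Cc1ccc2OC(C)(C)Oc2c1)C(=O)O | intermediate
13 | tert-butyl (R)-3-(2,2-dimethyl-1,3-benzodioxol-5-yl)-2-hydroxypropanoate | O[C@H](Cc1ccc2OC(C)(C)Oc2c1)C(=O)OC(C)(C)C | intermediate
14 | ketene: 5-bromo-2-(2,2-dimethyl-1,3-benzodioxol-5-yl)-7-(methoxymethoxy)-3-(oxomethylidene)-2,3-dihydro-1-benzofuran (racemic, not isolated) | O=C=C1C(c2ccc3OC(C)(C)Oc3c2)Oc2c(OCOC)cc(Br)cc12 | intermediate
15 | (R)-1-tert-butoxy-3-(2,2-dimethyl-1,3-benzodioxol-5-yl)-1-oxopropan-2-yl 5-bromo-2-(2,2-dimethyl-1,3-benzodioxol-5-yl)-7-(methoxymethoxy)-2,3-dihydro-1-benzofuran-3-carboxylate (mixture at C2 and C3) | O=C(O[C@H](Cc1ccc2OC(C)(C)Oc2c1)C(=O)OC(C)(C)C)C1C(c2ccc3OC(C)(C)Oc3c2)Oc2c(OCOC)cc(Br)cc12 | intermediate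
16 | (R)-1-tert-butoxy-3-(2,2-dimethyl-1,3-benzodioxol-5-yl)-1-oxopropan-2-yl 5-bromo-2-(2,2-dimethyl-1,3-benzodioxol-5-yl)-7-(methoxymethoxy)-1-benzofuran-3-carboxylate | O=C(O[C@H](Cc1ccc2OC(C)(C)Oc2c1)C(=O)OC(C)(C)C)c1c(-c2ccc3OC(C)(C)Oc3c2)oc2c(OCOC)cc(Br)cc12 | intermediate
17 | tert-butyl (R)-2-(acryloyloxy)-3-(2,2-dimethyl-1,3-benzodioxol-5-yl)propanoate | C=CC(=O)O[C@H](Cc1ccc2OC(C)(C)Oc2c1)C(=O)OC(C)(C)C | intermediate
18 | fully protected schizotenuin A (tris-acetonide, bis-tert-butyl ester, 7-O-MOM; E alkene, both danshensu centres R) | O=C(/C=C/c1cc(OCOC)c2oc(-c3ccc4OC(C)(C)Oc4c3)c(C(=O)O[C@H](Cc3ccc4OC(C)(C)Oc4c3)C(=O)OC(C)(C)C)c2c1)O[C@H](Cc1ccc2OC(C)(C)Oc2c1)C(=O)OC(C)(C)C | intermediate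
19 | schizotenuin A | O=C(/C=C/c1cc(O)c2oc(-c3ccc(O)c(O)c3)c(C(=O)O[C@H](Cc3ccc(O)c(O)c3)C(=O)O)c2c1)O[C@H](Cc1ccc(O)c(O)c1)C(=O)O | target

**Step count**

Total: 15 steps. Longest linear sequence: 10 steps (steps 1, 2, 4, 5, 6, 7, 11, 12, 14, 15).

**Three steps most likely to fail**

Step 11. The bimolecular capture of the ketene by the hindered secondary hydroxyl may be too slow, so that ketene dimerisation or hydration by adventitious water takes over, and part of the excited diazo ketone may be diverted into the 1,2-hydride shift from C2. Fallback, setting out from 9: irradiation in THF/H2O, where water in large excess traps the ketene, should give 5-bromo-2-(2,2-dimethyl-1,3-benzodioxol-5-yl)-7-(methoxymethoxy)-2,3-dihydro-1-benzofuran-3-carboxylic acid F1. Steglich esterification of this acid with 13 (DCC, DMAP, CH2Cl2, 0 °C) then forms the ester link in a separate operation and comes back to the route at 15.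

Step 6. The flavanone enolate may open by retro-oxa-Michael reaction to the chalcone phenoxide before it is C-acylated, returning chalcone 6 after work-up. Fallback, setting out from 7: heating with N,N-dimethylformamide dimethyl acetal in toluene, which needs no discrete metal enolate, should give the enaminone 6-bromo-3-[(dimethylamino)methylidene]-2-(2,2-dimethyl-1,3-benzodioxol-5-yl)-8-(methoxymethoxy)chroman-4-one F2. Diazo transfer to this enaminone with tosyl azide in MeCN (cycloaddition and cycloreversion with loss of the N-sulfonyl formamidine) comes back to the route at 9.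

Step 12. Hydride abstraction at C2 may be slowed by the adjacent ester, so that DDQ turns to oxidation at the benzylic methylene of the danshensu unit or degrades the electron-rich acetonide rings. Fallback, setting out from 9: the dehydrogenation is done before the danshensu unit is present.
- Irradiation of 9 in MeOH/CH2Cl2 should give methyl 5-bromo-2-(2,2-dimethyl-1,3-benzodioxol-5-yl)-7-(methoxymethoxy)-2,3-dihydro-1-benzofuran-3-carboxylate F3.
- DDQ in toluene at 80 °C then gives methyl 5-bromo-2-(2,2-dimethyl-1,3-benzodioxol-5-yl)-7-(methoxymethoxy)-1-benzofuran-3-carboxylate F4, which has no competing benzylic site.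
- Saponification (LiOH, THF/MeOH/H2O, 50 °C, then dilute HCl to pH 4) gives 5-bromo-2-(2,2-dimethyl-1,3-benzodioxol-5-yl)-7-(methoxymethoxy)-1-benzofuran-3-carboxylic acid F5.
- Yamaguchi esterification with 13 (2,4,6-trichlorobenzoyl chloride, Et3N, then DMAP, PhMe) comes back to the route at 16.

**Further compounds**

F1 | step 11 | 5-bromo-2-(2,2-dimethyl-1,3-benzodioxol-5-yl)-7-(methoxymethoxy)-2,3-dihydro-1-benzofuran-3-carboxylic acid (C2/C3 mixture) | OC(=O)C1C(c2ccc3OC(C)(C)Oc3c2)Oc2c(OCOC)cc(Br)cc12
F2 | step 6 | (E)-6-bromo-3-[(dimethylamino)methylidene]-2-(2,2-dimethyl-1,3-benzodioxol-5-yl)-8-(methoxymethoxy)chroman-4-one (racemic) | CN(C)/C=C1\C(c2ccc3OC(C)(C)Oc3c2)Oc2c(OCOC)cc(Br)cc2C1=O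
F3 | step 12 | methyl 5-bromo-2-(2,2-dimethyl-1,3-benzodioxol-5-yl)-7-(methoxymethoxy)-2,3-dihydro-1-benzofuran-3-carboxylate (C2/C3 mixture) | COC(=O)C1C(c2ccc3OC(C)(C)Oc3c2)Oc2c(OCOC)cc(Br)cc12
F4 | step 12 | methyl 5-bromo-2-(2,2-dimethyl-1,3-benzodioxol-5-yl)-7-(methoxymethoxy)-1-benzofuran-3-carboxylate | COC(=O)c1c(-c2ccc3OC(C)(C)Oc3c2)oc2c(OCOC)cc(Br)cc12
F5 | step 12 | 5-bromo-2-(2,2-dimethyl-1,3-benzodioxol-5-yl)-7-(methoxymethoxy)-1-benzofuran-3-carboxylic acid | OC(=O)c1c(-c2ccc3OC(C)(C)Oc3c2)oc2c(OCOC)cc(Br)cc12
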